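The oxolane is disconnected between C2 (pentyl-bearing, bound to the ring oxygen) and C3 (the carbinol). Reading the C2 pentyl as a vinyl group turns the cis O1–C2/C3–OH array of the ring into the retron of an intramolecular allylboration. A (Z)-γ-alkoxyallyl pinacol boronate, tethered through O1 and C5 to a masked aldehyde, closes the ring on unmasking: it forges C2–C3 and fixes C2, C3 (cis) and their trans relation to C5 in one bicyclic chair transition state. The acyclic precursor is a 2-deoxypentose acetal built from D-glyceraldehyde acetonide, whose stereocentre becomes the ester-bearing carbinol. The alkenyl chain enters late by epoxide opening, the palmitate last.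

Key step: step 5

Remark: oxolane locants are O1, C2 (pentyl), C3 (hydroxyl), C4, C5 (side chain); reagent 2 is taken to be the commercial antipode made from (−)-α-pinene.

Step 1
Reactants: 1 (4R)-2,2-dimethyl-1,3-dioxolane-4-carbaldehyde; 2 (+)-B-allyldiisopinocampheylborane
Product: 4 (1R)-1-[(4R)-2,2-dimethyl-1,3-dioxolan-4-yl]but-3-en-1-ol, via borinate ester 3 (not isolated)
Conditions: 2 (1.2 equiv, pentane solution), Et2O, −78 °C; then 3 M NaOH, 30 % H2O2, 0 °C → rt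
Reagents that add atoms: (+)-B-allyldiisopinocampheylborane (2) C=CCB([C@H]1C[C@H]2C[C@@H]([C@@H]1C)C2(C)C)[C@H]1C[C@H]2C[C@@H]([C@@H]1C)C2(C)C
Why: Brown allylation through a six-membered chair transition state; the reagent of the (−)-α-pinene series should override the Felkin preference of the aldehyde and give the (R)-carbinol, i.e. the syn (threo) 1,2-dioxygenated pair.

Step 2
Reactants: 4 (1R)-1-[(4R)-2,2-dimethyl-1,3-dioxolan-4-yl]but-3-en-1-ol
Product: 6 (1R)-1-[(4R)-2,2-dimethyl-1,3-dioxolan-4-yl]-3,3-dimethoxypropan-1-ol, via hydroxy aldehyde 5 (not isolated)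
Conditions: O3, CH2Cl2/MeOH 4:1, −78 °C; Me2S, −78 °C → rt; then HC(OMe)3, PPTS (5 mol %), MeOH, 0 °C → rt
Reagents that add atoms: trimethyl orthoformate COC(OC)OC; methanol CO
Why: ozonolysis of the terminal alkene with reductive work-up followed by orthoformate-driven acetalization should mask the aldehyde without touching either stereocentre.

Step 3
Reactants: 6 (1R)-1-[(4R)-2,2-dimethyl-1,3-dioxolan-4-yl]-3,3-dimethoxypropan-1-ol; 7 3-bromoprop-1-ene
Product: 8 (4R)-4-[(1R)-3,3-dimethoxy-1-(prop-2-enyloxy)propyl]-2,2-dimethyl-1,3-dioxolane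
Conditions: NaH (1.3 equiv), 7 (1.5 equiv), Bu4NI (5 mol %), THF, 0 °C → rt
Reagents that add atoms: 3-bromoprop-1-ene (7) C=CCBr
Why: Williamson etherification of the secondary alkoxide, in which no stereocentre takes part.

Step 4
Reactants: 8 (4R)-4-[(1R)-3,3-dimethoxy-1-(prop-2-enyloxy)propyl]-2,2-dimethyl-1,3-dioxolane
Product: 10 2-[(2Z)-3-{[(1R)-1-[(4R)-2,2-dimethyl-1,3-dioxolan-4-yl]-3,3-dimethoxypropyl]oxy}prop-2-enyl]-4,4,5,5-tetramethyl-1,3,2-dioxaborolane, via lithiated allyl ether 9 (not isolated)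
Conditions: s-BuLi (1.3 equiv), THF, −78 °C, 1 h; then 2-isopropoxy-4,4,5,5-tetramethyl-1,3,2-dioxaborolane (1.5 equiv), −78 → 0 °C; aq NH4Cl
Reagents that add atoms: 2-isopropoxy-4,4,5,5-tetramethyl-1,3,2-dioxaborolane CC(C)OB1OC(C)(C)C(C)(C)O1
Why: allylic α-lithiation of the allyl ether gives the oxygen-chelated (Z)-alkoxyallyllithium, and electrophilic borylation at its γ-carbon should deliver the (Z)-γ-alkoxyallylboronate with the enol ether geometry fixed by the chelate.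

Step 5
Reactants: 10 2-[(2Z)-3-{[(1R)-1-[(4R)-2,2-dimethyl-1,3-dioxolan-4-yl]-3,3-dimethoxypropyl]oxy}prop-2-enyl]-4,4,5,5-tetramethyl-1,3,2-dioxaborolane
Product: 13 (2S,3S,5R)-5-[(4R)-2,2-dimethyl-1,3-dioxolan-4-yl]-2-ethenyloxolan-3-ol, via aldehyde 11 (not isolated), via borate ester 12 (not isolated)
Conditions: LiBF4 (2 equiv), MeCN/H2O 50:1, 0.02 M, rt; aq NaHCO3 work-up
Reagents that add atoms: water O
Why: LiBF4-assisted hydrolysis of the dimethyl acetal frees aldehyde 11, whose carbonyl carbon is attacked by the oxygen-bearing γ-carbon of the allylboronate in an intramolecular allylboration through a six-membered Zimmerman–Traxler chair, boron passing to the new alkoxide (12) and the vinyl group emerging by allylic transposition; the closest known reaction is the intramolecular allylboration of (Z)-γ-alkoxyallylboronates with tethered aldehydes to cis-2-vinyl-3-hydroxy cyclic ethers. The oxolane closes in a 5-exo-trig mode at the aldehyde C=O, the new C2–C3 bond being shared by the five-membered ring and the chair, so the transition state is a cis-fused bicycle. At C2 and C3 the Z enol ether places the ring oxygen axial and the aldehyde chain equatorial on the chair, a gauche pair that the one-carbon bridge can span and that should give the cis 2-vinyl-3-ol. The existing C5 stereocentre should put its dioxolanyl group on the convex face of this bicycle, away from the boronate chair, hence trans to both the vinyl and the hydroxyl group, which is the (2S,3S,5R) array. The step needs γ-attack of the allyl unit (the inherent SE2′ course of allylboronates), an intact Z geometry (no isomerization at rt) and cleavage of the acyclic acetal in preference to the isopropylidene acetal and the enol ether (mild, nearly neutral conditions; high dilution against intermolecular allylation).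

Step 6
Reactants: 13 (2S,3S,5R)-5-[(4R)-2,2-dimethyl-1,3-dioxolan-4-yl]-2-ethenyloxolan-3-ol; 14 (4E)-oct-4-ene
Product: 16 (2S,3S,5R)-5-[(4R)-2,2-dimethyl-1,3-dioxolan-4-yl]-2-pentyloxolan-3-ol, via pentenyl alcohol 15 (not isolated)
Conditions: second-generation Grubbs catalyst RuCl2(=CHPh)(PCy3)(H2IMes) (5 mol %), 14 (5 equiv), CH2Cl2, 40 °C; then EtOAc, Pd/C (10 wt %), H2 (1 atm), rt, same flask
Reagents that add atoms: (4E)-oct-4-ene (14) CCC/C=C/CCC
Why: olefin cross-metathesis of the vinyl group with an excess of an unhindered internal alkene, followed by heterogeneous hydrogenation, should complete the pentyl chain without touching the ring stereocentres.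

Step 7
Reactants: 16 (2S,3S,5R)-5-[(4R)-2,2-dimethyl-1,3-dioxolan-4-yl]-2-pentyloxolan-3-ol
Product: 17 tert-butyl{[(2S,3S,5R)-5-[(4R)-2,2-dimethyl-1,3-dioxolan-4-yl]-2-pentyloxolan-3-yl]oxy}dimethylsilane
Conditions: TBSOTf (1.3 equiv), 2,6-lutidine (2.5 equiv), CH2Cl2, −78 → 0 °C
Reagents that add atoms: tert-butyldimethylsilyl trifluoromethanesulfonate CC(C)(C)[Si](C)(C)OS(=O)(=O)C(F)(F)F
Why: silylation of the hindered ring hydroxyl with the silyl triflate, so that later only the side-chain hydroxyl is free for acylation.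

Step 8
Reactants: 17 tert-butyl{[(2S,3S,5R)-5-[(4R)-2,2-dimethyl-1,3-dioxolan-4-yl]-2-pentyloxolan-3-yl]oxy}dimethylsilane
Product: 18 (1R)-1-[(2R,4S,5S)-4-{[tert-butyl(dimethyl)silyl]oxy}-5-pentyloxolan-2-yl]ethane-1,2-diol
Conditions: CuCl2·2H2O (2 equiv), MeCN, 0 °C → rt
Reagents that add atoms: none
Why: mild Lewis-acid hydrolysis of the terminal isopropylidene acetal, a reaction type that should spare a secondary TBS ether.

Step 9
Reactants: 18 (1R)-1-[(2R,4S,5S)-4-{[tert-butyl(dimethyl)silyl]oxy}-5-pentyloxolan-2-yl]ethane-1,2-diol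
Product: 20 tert-butyldimethyl{[(2S,3S,5R)-5-[(2R)-oxiran-2-yl]-2-pentyloxolan-3-yl]oxy}silane, via primary tosylate 19 (not isolated)
Conditions: NaH (2.5 equiv), N-tosylimidazole (1.05 equiv), THF, 0 °C → rt
Reagents that add atoms: none
Why: selective sulfonylation of the primary alkoxide and intramolecular Williamson closure by the neighbouring secondary alkoxide; the C–O bond at the stereocentre is not broken, so its configuration is retained.

Step 10
Reactants: 20 tert-butyldimethyl{[(2S,3S,5R)-5-[(2R)-oxiran-2-yl]-2-pentyloxolan-3-yl]oxy}silane; 21 8-bromooct-1-ene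
Product: 23 (1R)-1-[(2R,4S,5S)-4-{[tert-butyl(dimethyl)silyl]oxy}-5-pentyloxolan-2-yl]dec-9-en-1-ol, via oct-7-enylmagnesium bromide 22 (not isolated)
Conditions: 21, Mg turnings, THF, rt → 40 °C; then CuI (10 mol %), 20, THF, −30 → 0 °C; aq NH4Cl
Reagents that add atoms: 8-bromooct-1-ene (21, used as its Grignard reagent 22) C=CCCCCCCBr
Why: copper-catalysed Grignard opening of the terminal epoxide at its unsubstituted carbon (SN2) leaves the carbinol stereocentre intact and frees the only hydroxyl of the molecule.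

Step 11
Reactants: 23 (1R)-1-[(2R,4S,5S)-4-{[tert-butyl(dimethyl)silyl]oxy}-5-pentyloxolan-2-yl]dec-9-en-1-ol; 24 hexadecanoyl chloride
Product: 25 (1R)-1-[(2R,4S,5S)-4-{[tert-butyl(dimethyl)silyl]oxy}-5-pentyloxolan-2-yl]dec-9-enyl hexadecanoate
Conditions: 24 (1.5 equiv), pyridine, DMAP (0.2 equiv), CH2Cl2, 0 °C → rt
Reagents that add atoms: hexadecanoyl chloride (24) CCCCCCCCCCCCCCCC(Cl)=O
Why: DMAP-catalysed O-acylation of the single free secondary alcohol, which proceeds with retention at carbon.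

Step 12
Reactants: 25 (1R)-1-[(2R,4S,5S)-4-{[tert-butyl(dimethyl)silyl]oxy}-5-pentyloxolan-2-yl]dec-9-enyl hexadecanoate
Product: 26 (1R)-1-[(2R,4S,5S)-4-hydroxy-5-pentyloxolan-2-yl]dec-9-enyl hexadecanoate
Conditions: HF·pyridine, THF/pyridine, 0 °C → rt
Reagents that add atoms: none
Why: fluoride-mediated desilylation under mildly acidic conditions should leave the ester (no acyl migration across the ring) and the terminal alkene untouched.

Compound list
1 | (4R)-2,2-dimethyl-1,3-dioxolane-4-carbaldehyde (2,3-O-isopropylidene-D-glyceraldehyde) | O=C[C@H]1COC(C)(C)O1 | starting material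
2 | (+)-B-allyldiisopinocampheylborane, (−)-α-pinene series | C=CCB([C@H]1C[C@H]2C[C@@H]([C@@H]1C)C2(C)C)[C@H]1C[C@H]2C[C@@H]([C@@H]1C)C2(C)C | starting material
3 | (1R)-1-[(4R)-2,2-dimethyl-1,3-dioxolan-4-yl]but-3-enyl diisopinocampheylborinate | C=CC[C@@H](OB([C@H]1C[C@H]2C[C@@H]([C@@H]1C)C2(C)C)[C@H]1C[C@H]2C[C@@H]([C@@H]1C)C2(C)C)[C@H]1COC(C)(C)O1 | intermediate
4 | (1R)-1-[(4R)-2,2-dimethyl-1,3-dioxolan-4-yl]but-3-en-1-ol | C=CC[C@@H](O)[C@H]1COC(C)(C)O1 | intermediate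
5 | (3R)-3-[(4R)-2,2-dimethyl-1,3-dioxolan-4-yl]-3-hydroxypropanal | O=CC[C@@H](O)[C@H]1COC(C)(C)O1 | intermediate
6 | (1R)-1-[(4R)-2,2-dimethyl-1,3-dioxolan-4-yl]-3,3-dimethoxypropan-1-ol | COC(OC)C[C@@H](O)[C@H]1COC(C)(C)O1 | intermediate
7 | 3-bromoprop-1-ene (allyl bromide) | C=CCBr | starting material
8 | (4R)-4-[(1R)-3,3-dimethoxy-1-(prop-2-enyloxy)propyl]-2,2-dimethyl-1,3-dioxolane | COC(OC)C[C@@H](OCC=C)[C@H]1COC(C)(C)O1 | intermediate
9 | [(2Z)-3-{[(1R)-1-[(4R)-2,2-dimethyl-1,3-dioxolan-4-yl]-3,3-dimethoxypropyl]oxy}prop-2-enyl]lithium | COC(OC)C[C@@H](O/C=C\C[Li])[C@H]1COC(C)(C)O1 | intermediate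
10 | 2-[(2Z)-3-{[(1R)-1-[(4R)-2,2-dimethyl-1,3-dioxolan-4-yl]-3,3-dimethoxypropyl]oxy}prop-2-enyl]-4,4,5,5-tetramethyl-1,3,2-dioxaborolane | COC(OC)C[C@@H](O/C=C\CB1OC(C)(C)C(C)(C)O1)[C@H]2COC(C)(C)O2 | intermediate
11 | (3R)-3-[(4R)-2,2-dimethyl-1,3-dioxolan-4-yl]-3-{[(1Z)-3-(4,4,5,5-tetramethyl-1,3,2-dioxaborolan-2-yl)prop-1-enyl]oxy}propanal | O=CC[C@@H](O/C=C\CB1OC(C)(C)C(C)(C)O1)[C@H]2COC(C)(C)O2 | intermediate
12 | 2-{[(2S,3S,5R)-5-[(4R)-2,2-dimethyl-1,3-dioxolan-4-yl]-2-ethenyloxolan-3-yl]oxy}-4,4,5,5-tetramethyl-1,3,2-dioxaborolane | CC1(C)OC[C@@H](O1)[C@H]2C[C@H](OB3OC(C)(C)C(C)(C)O3)[C@H](C=C)O2 | intermediate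
13 | (2S,3S,5R)-5-[(4R)-2,2-dimethyl-1,3-dioxolan-4-yl]-2-ethenyloxolan-3-ol | CC1(C)OC[C@@H](O1)[C@H]2C[C@H](O)[C@H](C=C)O2 | intermediate
14 | (4E)-oct-4-ene | CCC/C=C/CCC | starting material
15 | (2S,3S,5R)-5-[(4R)-2,2-dimethyl-1,3-dioxolan-4-yl]-2-[(1E)-pent-1-enyl]oxolan-3-ol | CC1(C)OC[C@@H](O1)[C@H]2C[C@H](O)[C@H](/C=C/CCC)O2 | intermediate
16 | (2S,3S,5R)-5-[(4R)-2,2-dimethyl-1,3-dioxolan-4-yl]-2-pentyloxolan-3-ol | CC1(C)OC[C@@H](O1)[C@H]2C[C@H](O)[C@H](CCCCC)O2 | intermediate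
17 | tert-butyl{[(2S,3S,5R)-5-[(4R)-2,2-dimethyl-1,3-dioxolan-4-yl]-2-pentyloxolan-3-yl]oxy}dimethylsilane | CC1(C)OC[C@@H](O1)[C@H]2C[C@H](O[Si](C)(C)C(C)(C)C)[C@H](CCCCC)O2 | intermediate
18 | (1R)-1-[(2R,4S,5S)-4-{[tert-butyl(dimethyl)silyl]oxy}-5-pentyloxolan-2-yl]ethane-1,2-diol | OC[C@@H](O)[C@H]1C[C@H](O[Si](C)(C)C(C)(C)C)[C@H](CCCCC)O1 | intermediate
19 | (2R)-2-[(2R,4S,5S)-4-{[tert-butyl(dimethyl)silyl]oxy}-5-pentyloxolan-2-yl]-2-hydroxyethyl 4-methylbenzenesulfonate | Cc1ccc(cc1)S(=O)(=O)OC[C@@H](O)[C@H]1C[C@H](O[Si](C)(C)C(C)(C)C)[C@H](CCCCC)O1 | intermediate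
20 | tert-butyldimethyl{[(2S,3S,5R)-5-[(2R)-oxiran-2-yl]-2-pentyloxolan-3-yl]oxy}silane | C1O[C@H]1[C@H]2C[C@H](O[Si](C)(C)C(C)(C)C)[C@H](CCCCC)O2 | intermediate
21 | 8-bromooct-1-ene | C=CCCCCCCBr | starting material
22 | oct-7-en-1-ylmagnesium bromide | C=CCCCCCC[Mg]Br | intermediate
23 | (1R)-1-[(2R,4S,5S)-4-{[tert-butyl(dimethyl)silyl]oxy}-5-pentyloxolan-2-yl]dec-9-en-1-ol | C=CCCCCCCC[C@@H](O)[C@H]1C[C@H](O[Si](C)(C)C(C)(C)C)[C@H](CCCCC)O1 | intermediate
24 | hexadecanoyl chloride (palmitoyl chloride) | CCCCCCCCCCCCCCCC(Cl)=O | starting material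
25 | (1R)-1-[(2R,4S,5S)-4-{[tert-butyl(dimethyl)silyl]oxy}-5-pentyloxolan-2-yl]dec-9-enyl hexadecanoate | C=CCCCCCCC[C@@H](OC(=O)CCCCCCCCCCCCCCC)[C@H]1C[C@H](O[Si](C)(C)C(C)(C)C)[C@H](CCCCC)O1 | intermediate
26 | (1R)-1-[(2R,4S,5S)-4-hydroxy-5-pentyloxolan-2-yl]dec-9-enyl hexadecanoate | C=CCCCCCCC[C@@H](OC(=O)CCCCCCCCCCCCCCC)[C@H]1C[C@H](O)[C@H](CCCCC)O1 | target

Total step count: 12. Longest linear sequence: 12 steps (from 1; the Grignard reagent is made within step 10).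

Steps most likely to fail: step 5, step 4, step 6.

Step 5: the unmasking may consume the enol ether or the C–B bond (vinyl ether hydrolysis, protodeboronation) faster than it frees the aldehyde. The fallback sets out from 8 and comes back at 11, generating the aldehyde oxidatively instead of hydrolytically. The acetal of 8 is hydrolysed before any boron is present (LiBF4, wet MeCN) to (3R)-3-[(4R)-2,2-dimethyl-1,3-dioxolan-4-yl]-3-(prop-2-enyloxy)propanal F1. Reduction (NaBH4, MeOH, 0 °C) gives (3R)-3-[(4R)-2,2-dimethyl-1,3-dioxolan-4-yl]-3-(prop-2-enyloxy)propan-1-ol F2. Double deprotonation (s-BuLi, 2.3 equiv, THF, −78 °C) and trapping with 2-isopropoxy-4,4,5,5-tetramethyl-1,3,2-dioxaborolane give (3R)-3-[(4R)-2,2-dimethyl-1,3-dioxolan-4-yl]-3-{[(1Z)-3-(4,4,5,5-tetramethyl-1,3,2-dioxaborolan-2-yl)prop-1-enyl]oxy}propan-1-ol F3. Dess–Martin periodinane (NaHCO3, CH2Cl2, 0 °C) should oxidize F3 to 11 under neutral, water-free conditions, and ring closure to 13 then follows as in step 5.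

Step 4: the lithiated ether may take up boron at the α- instead of the γ-carbon, or the boronate may be lost on isolation. The fallback sets out from 8 and comes back at 13, replacing the allylboron by an allyltin cyclization. Quenching the same anion with Bu3SnCl should give the chromatographically stable tributyl[(2Z)-3-{[(1R)-1-[(4R)-2,2-dimethyl-1,3-dioxolan-4-yl]-3,3-dimethoxypropyl]oxy}prop-2-enyl]stannane F4. LiBF4 in wet MeCN frees (3R)-3-[(4R)-2,2-dimethyl-1,3-dioxolan-4-yl]-3-{[(1Z)-3-(tributylstannyl)prop-1-enyl]oxy}propanal F5. F5 is cyclized thermally (toluene, 110 °C) through the cyclic six-membered transition state of the (Z)-allylstannane, and KF work-up removes tin to give 13.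

Step 6: cross-metathesis may stall at the hindered allylic ether or be eroded by alkene migration. The fallback sets out from 13 and comes back at 17, building the chain by hydroboration and cuprate displacement. Silylation (TBSOTf, 2,6-lutidine) gives tert-butyl{[(2S,3S,5R)-5-[(4R)-2,2-dimethyl-1,3-dioxolan-4-yl]-2-ethenyloxolan-3-yl]oxy}dimethylsilane F6. Hydroboration–oxidation (9-BBN, THF; NaOH, H2O2) gives 2-[(2S,3S,5R)-3-{[tert-butyl(dimethyl)silyl]oxy}-5-[(4R)-2,2-dimethyl-1,3-dioxolan-4-yl]oxolan-2-yl]ethan-1-ol F7. Tosylation (TsCl, pyridine) gives 2-[(2S,3S,5R)-3-{[tert-butyl(dimethyl)silyl]oxy}-5-[(4R)-2,2-dimethyl-1,3-dioxolan-4-yl]oxolan-2-yl]ethyl 4-methylbenzenesulfonate F8. Displacement with n-Pr2CuLi (Et2O, −40 °C) completes the pentyl chain of 17.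

Further compounds
F1 | step 5 | (3R)-3-[(4R)-2,2-dimethyl-1,3-dioxolan-4-yl]-3-(prop-2-enyloxy)propanal | O=CC[C@@H](OCC=C)[C@H]1COC(C)(C)O1
F2 | step 5 | (3R)-3-[(4R)-2,2-dimethyl-1,3-dioxolan-4-yl]-3-(prop-2-enyloxy)propan-1-ol | OCC[C@@H](OCC=C)[C@H]1COC(C)(C)O1
F3 | step 5 | (3R)-3-[(4R)-2,2-dimethyl-1,3-dioxolan-4-yl]-3-{[(1Z)-3-(4,4,5,5-tetramethyl-1,3,2-dioxaborolan-2-yl)prop-1-enyl]oxy}propan-1-ol | OCC[C@@H](O/C=C\CB1OC(C)(C)C(C)(C)O1)[C@H]2COC(C)(C)O2
F4 | step 4 | tributyl[(2Z)-3-{[(1R)-1-[(4R)-2,2-dimethyl-1,3-dioxolan-4-yl]-3,3-dimethoxypropyl]oxy}prop-2-enyl]stannane | COC(OC)C[C@@H](O/C=C\C[Sn](CCCC)(CCCC)CCCC)[C@H]1COC(C)(C)O1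
F5 | step 4 | (3R)-3-[(4R)-2,2-dimethyl-1,3-dioxolan-4-yl]-3-{[(1Z)-3-(tributylstannyl)prop-1-enyl]oxy}propanal | O=CC[C@@H](O/C=C\C[Sn](CCCC)(CCCC)CCCC)[C@H]1COC(C)(C)O1
F6 | step 6 | tert-butyl{[(2S,3S,5R)-5-[(4R)-2,2-dimethyl-1,3-dioxolan-4-yl]-2-ethenyloxolan-3-yl]oxy}dimethylsilane | CC1(C)OC[C@@H](O1)[C@H]2C[C@H](O[Si](C)(C)C(C)(C)C)[C@H](C=C)O2
F7 | step 6 | 2-[(2S,3S,5R)-3-{[tert-butyl(dimethyl)silyl]oxy}-5-[(4R)-2,2-dimethyl-1,3-dioxolan-4-yl]oxolan-2-yl]ethan-1-ol | CC1(C)OC[C@@H](O1)[C@H]2C[C@H](O[Si](C)(C)C(C)(C)C)[C@H](CCO)O2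
F8 | step 6 | 2-[(2S,3S,5R)-3-{[tert-butyl(dimethyl)silyl]oxy}-5-[(4R)-2,2-dimethyl-1,3-dioxolan-4-yl]oxolan-2-yl]ethyl 4-methylbenzenesulfonate | CC1(C)OC[C@@H](O1)[C@H]2C[C@H](O[Si](C)(C)C(C)(C)C)[C@H](CCOS(=O)(=O)c3ccc(C)cc3)O2
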